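- Late in the dawn run substrate stands still: 91% left at 25.0 h, 91% at 50.0 h. Yet that loss of 9.00% is less than the partner charged, 30.0% of the substrate charge. So I assume the protic impurity takes partner away; the assumption is untested, since dawn, midnight and summer share one impurity charge.

| flask | substrate | partner | protic impurity | remark | time |
|---|---|---|---|---|---|
| dawn | 0.50 M | 0.15 M | 0.25 M | run made earlier |  |
| midnight | 0.50 M | 0.22 M | 0.25 M | run made earlier |  |
| summer | 0.25 M | 0.30 M | 0.25 M | run made earlier |  |
| flask | 0.50 M | 0.300 M | 0.250 M |  | 40 h |

- dawn (time / h: side product / %, target / %, substrate / %): 12.0: 0, 1, 96; 25.0: 5, 2, 91; 40.0: 5, 1, 90; 50.0: 10, 1, 91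
- midnight (time / h: side product / %, target / %, substrate / %): 4.00: 2, 0, 97; 8.00: 3, 0, 95; 20.0: 7, 2, 92; 50.0: 16, 0, 85
- summer (time / h: side product / %, target / %, substrate / %): 6.00: 0, 2, 94; 15.0: 6, 7, 90; 30.0: 12, 5, 81; 50.0: 18, 4, 75

(readings scatter by 1.5 percentage points)

- in percentages every species weighs as the substrate in it: one side product counts as two
- what was read earlier has a scatter of 1.5 percentage points, one standard deviation

- where most of what was charged as substrate, at 40 h is found (substrate / target / side product)
- the largest share itself, whichever of these holds it, in percent of the substrate charged

- Work with the fraction left, through its log-loss: the natural log of its reciprocal. From dawn to summer the partner-to-impurity ratio goes up to twice its value, and the log-loss at 50.0 h goes from 0.0943 to 0.288. Call the power that joins them the steepness, 1.61, a reading with the scatter in it, and with the different substrate charges of those two runs in it as well.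

- The flask has summer's ratio, 1.20. Treating substrate as pseudo-first-order, you may borrow summer's curve, though the flask holds twice the substrate.

- That curve falls at 0.00702 h⁻¹ up to 30.0 h, then bends to 0.00385 h⁻¹, still falling. Averaging the two log-losses gives 0.249 at 40 h, so I reckon 77.9% substrate left.

- The forecast says substrate, 82%, above my figure, and notes: “Partner now exceeds the protic impurity, which is a possible complication”.

- The flask gives substrate, 75.9%, a log-loss of 0.276. At the start of the flask, the step of partner with protic impurity uses partner 8.5 times as fast as the step of substrate with partner. Take the flask's partner down to 0.261 M: the steepness reckons a rise in substrate of 4.3 percentage points, and the simulated move at that partner is 5 points.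

    substrate + target → side product (k = 0.150 L mol⁻¹ h⁻¹)
    substrate + partner + target → 2 target (k = 0.870 L² mol⁻² h⁻¹)
    substrate + partner → target (k = 0.0230 L mol⁻¹ h⁻¹)
    partner + protic impurity → quenched reagent (k = 0.390 L mol⁻¹ h⁻¹)

- In a neighbour flask, charged like the flask but with 1.0 M protic impurity, the ratio is a quarter of the flask's, so the steepness gives 97.1% substrate left. The simulation gives 95.5%.

The earlier runs and the new flask come from a simulation for substances that don't exist, noise included.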